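**Retrosynthetic overview**
1. The ester C–O bond is not made by acylating 2-phenylethanol: it comes from adding a carboxylic acid across styrene (photoredox anti-Markovnikov hydroacyloxylation, the key step).
2. Target 6 is cut at C11–C12 of the acyl chain into 2-phenylethyl 11-bromoundecanoate 3 and tridecyl Grignard 5 (Cu-catalysed sp3–sp3 coupling on the intact ester; C11 + C13 = C24, so no C24 acid is bought).
3. 3 comes from styrene 1 and 11-bromoundecanoic acid 2; 5 comes from 1-bromotridecane 4 and Mg.
4. No ring is formed; the phenyl ring arrives intact in styrene.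

Assumption: the target has no stereocentre and no stereogenic double bond, so "single enantiomer" imposes no stereochemical task.

**Step 1**
Reactants: 1 styrene; 2 11-bromoundecanoic acid
Product: 3 2-phenylethyl 11-bromoundecanoate
Conditions: 9-mesityl-10-methylacridinium BF4 (5 mol%), (PhS)2 (10 mol%), 2,6-lutidine (20 mol%), DCE, 450 nm LEDs, 25 °C, N2; 2 (3 equiv), 1 (1 equiv) added by syringe pump
Reagents that add atoms: none
Why: Acridinium photoredox anti-Markovnikov hydroacyloxylation of a styrene: SET oxidation of 1 gives the radical cation, carboxylate attacks the terminal carbon to leave the benzylic radical, and H-atom transfer from PhSH gives the primary ester; the alkyl bromide is inert and no stereocentre is created.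

**Step 2**
Reactants: 4 1-bromotridecane
Product: 5 tridecylmagnesium bromide
Conditions: Mg turnings (1.3 equiv), cat. I2, THF, 45 °C, slow addition of 4; kept as a titrated ca. 0.8 M solution under Ar
Reagents that add atoms: magnesium, [Mg]
Why: Grignard formation by oxidative insertion of Mg into a primary C–Br bond; dilution and slow addition suppress Wurtz homocoupling.

**Step 3**
Reactants: 3 2-phenylethyl 11-bromoundecanoate; 5 tridecylmagnesium bromide
Product: 6 2-phenylethyl tetracosanoate
Conditions: Li2CuCl4 (3 mol%), NMP (4 equiv), THF, 0 to 20 °C, 5 (1.3 equiv) added over 2 h; aq. NH4Cl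
Reagents that add atoms: none
Why: Kochi–Cahiez copper-catalysed alkyl–alkyl cross-coupling: the catalytic cuprate displaces the primary bromide much faster than the slowly added Grignard attacks the ester in THF/NMP, which closes the C24 chain without creating a stereocentre.

**Compound list**
1 | styrene | C=Cc1ccccc1 | starting material
2 | 11-bromoundecanoic acid | OC(=O)CCCCCCCCCCBr | starting material
3 | 2-phenylethyl 11-bromoundecanoate | BrCCCCCCCCCCC(=O)OCCc1ccccc1 | intermediate
4 | 1-bromotridecane | CCCCCCCCCCCCCBr | starting material
5 | tridecylmagnesium bromide | CCCCCCCCCCCCC[Mg]Br | intermediate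
6 | 2-phenylethyl tetracosanoate | CCCCCCCCCCCCCCCCCCCCCCCC(=O)OCCc1ccccc1 | target

**Total step count:** 3
**Longest linear sequence:** 2 steps (1 and 2 to 3 to 6; or 4 to 5 to 6)

**Steps most likely to fail**

Step 1 is the riskiest. The styrene radical cation may polymerise or dimerise faster than the carboxylate traps it, and the thiol cocatalyst can be slowly alkylated by the bromide. The fallback sets out from 2 and comes back at 3. Acid 2 is added across phenylacetylene (C#Cc1ccccc1) instead of styrene by Ru-catalysed anti-Markovnikov hydro-oxycarbonylation ([Ru(methallyl)2(dppb)] 1 mol%, toluene, 65 °C), which gives (Z)-2-phenylethenyl 11-bromoundecanoate F1. The enol-ester C=C of F1 is then hydrogenated (H2 1 atm, 5% Rh/Al2O3, EtOAc, 25 °C, stopped after 1 equiv) to give 3.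

Step 3 is next. The Grignard may add to the ester (ketone or tertiary alcohol), or homocouple to hexacosane. The fallback sets out from 3 and comes back at 6, and uses no organomagnesium. 1-Tridecene (C=CCCCCCCCCCCC) is hydroborated with 9-BBN (THF, 25 °C) to give 9-tridecyl-9-borabicyclo[3.3.1]nonane F2. F2 is coupled in the same flask with 3 by an ester-tolerant alkyl–alkyl Suzuki reaction (Pd(OAc)2 4 mol%, PCy3 8 mol%, K3PO4·H2O 1.2 equiv, THF, 25 °C) to give 6.

Step 2 is the least risky. Wurtz coupling could lower the titre and carry hexacosane forward. The fallback sets out from 4 and comes back at 6. Zinc is inserted into 4 (Zn dust 1.5 equiv, I2 5 mol%, DMA, 80 °C) to give tridecylzinc bromide F3. F3 is joined to 3 by a Pd-catalysed alkyl–alkyl Negishi coupling (Pd2(dba)3 2 mol%, PCyp3 8 mol%, N-methylimidazole 1.2 equiv, THF/NMP, 80 °C) to give 6.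

**Further compounds**
F1 | step 1 | (Z)-2-phenylethenyl 11-bromoundecanoate | BrCCCCCCCCCCC(=O)O/C=C\c1ccccc1
F2 | step 3 | 9-tridecyl-9-borabicyclo[3.3.1]nonane | CCCCCCCCCCCCCB1C2CCCC1CCC2
F3 | step 2 | tridecylzinc bromide | CCCCCCCCCCCCC[Zn]Br
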